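**Retrosynthetic overview**

1. Ring numbering: C1 (alkene carbon bearing C7H2OH), C2 (ketone), C3 (side-chain ester), C4 (isopropyl), C5 (isobutyrate), C6 (alkene CH). The two esters are cut at C3–O (acylation, retention) and C5–O (Mitsunobu, inversion), and the C4 isopropyl is traced back to isopropenyl.
2. The route rests on the C5 carbinol next to the C4 isopropenyl carbon, which is the product pattern of a carbonyl-ene reaction. Cutting C4–C5 opens the only ring to a C5 aldehyde facing a C4=C(CH3)2 alkene.
3. The (Z)-C5–C6=C1–C2 4-oxo-enal so exposed is a 2,3-disubstituted furan opened by singlet oxygen. The C3 carbinol, the only stereocentre made with a chiral reagent, relays C4 and C5 in the ring closure.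
4. The furan comes from furan-3-ylmethanol (C2 lithiation, addition to 3-methylbut-2-enal, oxidation, oxazaborolidine reduction). The side-chain acid comes from (tert-butyldimethylsilyloxy)acetaldehyde by Wittig olefination.

Key step: step 7

Assumption (remark on the chemistry): in step 4 the 3-substituted furyl group of ketone 6 is taken as the larger carbonyl substituent. Both substituents are planar π-systems, so the configuration of 7 is to be confirmed through its MTPA esters and the antipodal catalyst used if the sense proves reversed.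

**Route**

Step 1
Reactants: 1 furan-3-ylmethanol; 2 3-methylbut-2-enal
Product: 4 (±)-1-[3-(hydroxymethyl)furan-2-yl]-3-methylbut-2-en-1-ol, via 2-lithio-3-(lithiooxymethyl)furan 3 (not isolated)
Conditions: n-BuLi (2.2 equiv), THF, −78 → 0 °C; then 2, −78 °C; aq. NH4Cl
Reagents that add atoms: none
Why: Alkoxide-directed α-lithiation puts lithium on furan C2 (between the ring oxygen and the CH2OLi group) and the furyllithium adds 1,2 to the β,β-disubstituted enal; the carbinol is racemic here and is corrected in steps 3 and 4.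

Step 2
Reactants: 4 (±)-1-[3-(hydroxymethyl)furan-2-yl]-3-methylbut-2-en-1-ol
Product: 5 (±)-3-methyl-1-{3-[(triisopropylsilyloxy)methyl]furan-2-yl}but-2-en-1-ol
Conditions: TIPSCl (1.05 equiv), imidazole, DMF, 0 °C
Reagents that add atoms: chlorotriisopropylsilane, CC(C)[Si](Cl)(C(C)C)C(C)C
Why: Silyl ether formation with the bulky chlorosilane should take the primary hydroxyl and leave the hindered secondary allylic one, which also prevents over-oxidation of the furylic CH2OH in step 3.

Step 3
Reactants: 5 (±)-3-methyl-1-{3-[(triisopropylsilyloxy)methyl]furan-2-yl}but-2-en-1-ol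
Product: 6 3-methyl-1-{3-[(triisopropylsilyloxy)methyl]furan-2-yl}but-2-en-1-one
Conditions: activated MnO2, CH2Cl2, rt
Reagents that add atoms: none
Why: MnO2 oxidises the doubly activated (allylic and furylic) secondary alcohol selectively and leaves furan, alkene and silyl ether untouched.

Step 4
Reactants: 6 3-methyl-1-{3-[(triisopropylsilyloxy)methyl]furan-2-yl}but-2-en-1-one
Product: 7 (R)-3-methyl-1-{3-[(triisopropylsilyloxy)methyl]furan-2-yl}but-2-en-1-ol
Conditions: (S)-Me-CBS oxazaborolidine [(3aS)-1-methyl-3,3-diphenyltetrahydro-1H,3H-pyrrolo[1,2-c][1,3,2]oxazaborole] (0.2–1.0 equiv), catecholborane, toluene, −78 °C; then MeOH, aq. NaOH wash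
Reagents that add atoms: none
Why: Corey–Bakshi–Shibata reduction, in which the catalyst–borane complex binds the carbonyl lone pair anti to the larger (ortho-substituted furyl) group and delivers hydride within the complex, which for the (S)-catalyst should give the (R)-carbinol (the C3 stereocentre), catecholborane at low temperature keeping the reduction 1,2.

Step 5
Reactants: 7 (R)-3-methyl-1-{3-[(triisopropylsilyloxy)methyl]furan-2-yl}but-2-en-1-ol
Product: 8 (R)-2-[3-methyl-1-(triethylsilyloxy)but-2-en-1-yl]-3-[(triisopropylsilyloxy)methyl]furan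
Conditions: TESCl, imidazole, DMAP (cat.), CH2Cl2, 0 °C
Reagents that add atoms: chlorotriethylsilane, CC[Si](Cl)(CC)CC
Why: Silylation under basic conditions avoids ionisation of the acid-labile furyl allyl carbinol and gives a C3 ether that can later be removed beside the primary TIPS ether.

Step 6
Reactants: 8 (R)-2-[3-methyl-1-(triethylsilyloxy)but-2-en-1-yl]-3-[(triisopropylsilyloxy)methyl]furan
Product: 10 (2Z,5R)-7-methyl-4-oxo-5-(triethylsilyloxy)-3-[(triisopropylsilyloxy)methyl]octa-2,6-dienal, via furan endoperoxide 9 (not isolated)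
Conditions: O2, 5,10,15,20-tetraphenylporphyrin (cat.), hν (visible), CH2Cl2, −78 °C; then Me2S (2 equiv), −78 → 0 °C; used crude
Reagents that add atoms: dioxygen, O=O
Why: The [4+2] cycloaddition of singlet oxygen to the electron-rich furan should be much faster than its ene reaction with the trisubstituted alkene (deactivated by the allylic silyloxy group), and Me2S reduction of the endoperoxide (Kornblum–DeLaMare-type fragmentation) gives the 4-oxo-enal with the (Z) geometry inherited from the ring.

Step 7
Reactants: 10 (2Z,5R)-7-methyl-4-oxo-5-(triethylsilyloxy)-3-[(triisopropylsilyloxy)methyl]octa-2,6-dienal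
Product: 11 (4R,5S,6R)-4-hydroxy-5-(prop-1-en-2-yl)-6-(triethylsilyloxy)-2-[(triisopropylsilyloxy)methyl]cyclohex-2-en-1-one (overview numbering 3R,4S,5R; C3-OTES/C4 trans; C4/C5-OH trans)
Conditions: Me2AlCl (1.5 equiv, hexanes), CH2Cl2, −78 → −40 °C; aq. NaHCO3/Rochelle salt
Reagents that add atoms: none
Why: Me2AlCl binds the aldehyde oxygen of 10 and the C4=C(CH3)2 bond adds through C4 to C5 while a hydrogen of one allylic methyl passes to the aldehyde oxygen within one cyclic array, after which the alcohol–aluminium complex loses methane to a non-acidic alkoxide that shields the product from proton-induced decay. The closest known reaction is the Lewis-acid type-one intramolecular carbonyl-ene cyclisation (citronellal to isopulegol, neral to isopiperitenol). The cyclohexenone ring is closed by the C4–C5 bond through a half-chair array of C5, C6, C1, C2, C3 and C4 with the aldehyde C=O exocyclic (6-exo-trig at C5), the (Z) geometry of C6=C1 holding C5 within reach of C4. C4 is set by C3: allylic 1,3-strain with the methyl group cis to C3 keeps the C3–H bond in the alkene plane, so C2 and the silyloxy group lie on opposite faces and C5 must add anti to the OTES group (3,4-trans). C5 is set by the half-chair, in which the aluminium-bound oxygen should take the pseudo-equatorial site next to the pseudo-equatorial C4 substituent (4,5-trans expected). The step needs the aldehyde and not the ketone to act as enophile, which is secured because only attack at C5 gives a six-membered ring, and it needs hydrogen transfer to outrun Z-to-E isomerisation and chloride capture, which low temperature and the proton-scavenging Al–CH3 bonds should favour.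

Step 8
Reactants: 11 (4R,5S,6R)-4-hydroxy-5-(prop-1-en-2-yl)-6-(triethylsilyloxy)-2-[(triisopropylsilyloxy)methyl]cyclohex-2-en-1-one; 12 isobutyric acid
Product: 13 (1S,5R,6S)-4-oxo-6-(prop-1-en-2-yl)-5-(triethylsilyloxy)-3-[(triisopropylsilyloxy)methyl]cyclohex-2-en-1-yl 2-methylpropanoate
Conditions: PPh3, DIAD, 12 (3 equiv each), toluene, −20 °C → rt
Reagents that add atoms: none
Why: Mitsunobu esterification, in which the allylic C5 oxyphosphonium is displaced by isobutyrate with SN2 inversion, turning the 4,5-trans alcohol into the 4,5-cis isobutyrate of the target (SN2' attack at the fully substituted C1 is not expected).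

Step 9
Reactants: 13 (1S,5R,6S)-4-oxo-6-(prop-1-en-2-yl)-5-(triethylsilyloxy)-3-[(triisopropylsilyloxy)methyl]cyclohex-2-en-1-yl 2-methylpropanoate
Product: 14 (1S,5R,6S)-4-oxo-6-(propan-2-yl)-5-(triethylsilyloxy)-3-[(triisopropylsilyloxy)methyl]cyclohex-2-en-1-yl 2-methylpropanoate
Conditions: H2 (1 atm), RhCl(PPh3)3 (10 mol%), benzene/EtOH, rt
Reagents that add atoms: none
Why: Homogeneous hydrogenation with RhCl(PPh3)3 reduces the unhindered 1,1-disubstituted isopropenyl alkene and leaves the trisubstituted, conjugated C1=C6 bond and the allylic ester alone (as in carvone to carvotanacetone); no stereocentre is created.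

Step 10
Reactants: 14 (1S,5R,6S)-4-oxo-6-(propan-2-yl)-5-(triethylsilyloxy)-3-[(triisopropylsilyloxy)methyl]cyclohex-2-en-1-yl 2-methylpropanoate
Product: 15 (1S,5R,6R)-5-hydroxy-4-oxo-6-(propan-2-yl)-3-[(triisopropylsilyloxy)methyl]cyclohex-2-en-1-yl 2-methylpropanoate
Conditions: pyridinium p-toluenesulfonate (0.3 equiv), MeOH/CH2Cl2, 0 °C → rt
Reagents that add atoms: none
Why: Mild acid-catalysed methanolysis cleaves the secondary triethylsilyl ether far faster than the primary triisopropylsilyl ether and does not touch the isobutyrate or epimerise the α-ketol carbon C3 (the C4 descriptor changes only through substituent priorities).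

Step 11
Reactants: 16 (tert-butyldimethylsilyloxy)acetaldehyde; 17 ethyl 2-(triphenylphosphoranylidene)propanoate
Product: 18 ethyl (E)-4-(tert-butyldimethylsilyloxy)-2-methylbut-2-enoate
Conditions: CH2Cl2, rt
Reagents that add atoms: none
Why: Wittig olefination with a stabilised, α-branched ylide gives the (E)-trisubstituted enoate (ester trans to the CH2OTBS group).

Step 12
Reactants: 18 ethyl (E)-4-(tert-butyldimethylsilyloxy)-2-methylbut-2-enoate
Product: 19 (E)-4-(tert-butyldimethylsilyloxy)-2-methylbut-2-enoic acid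
Conditions: LiOH·H2O, THF/MeOH/H2O, 0 °C → rt; then 1 M HCl to pH 4, 0 °C
Reagents that add atoms: lithium hydroxide, [Li+].[OH-]
Why: Saponification of the ethyl ester; the primary TBS ether tolerates hydroxide and a brief cold acidification, and the (E)-enoate is the stable geometry.

Step 13
Reactants: 15 (1S,5R,6R)-5-hydroxy-4-oxo-6-(propan-2-yl)-3-[(triisopropylsilyloxy)methyl]cyclohex-2-en-1-yl 2-methylpropanoate; 19 (E)-4-(tert-butyldimethylsilyloxy)-2-methylbut-2-enoic acid
Product: 21 (1R,5S,6S)-5-(isobutyryloxy)-2-oxo-6-(propan-2-yl)-3-[(triisopropylsilyloxy)methyl]cyclohex-3-en-1-yl (E)-4-(tert-butyldimethylsilyloxy)-2-methylbut-2-enoate, via mixed 2,4,6-trichlorobenzoic anhydride 20 (not isolated)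
Conditions: 19, 2,4,6-trichlorobenzoyl chloride, Et3N, THF, rt; then 15, DMAP, toluene, rt
Reagents that add atoms: none
Why: Yamaguchi esterification acylates the hindered C3 hydroxyl at oxygen with retention; the 3,4-trans arrangement is also the more stable one, so base-induced epimerisation at C3 is not a threat.

Step 14
Reactants: 21 (1R,5S,6S)-5-(isobutyryloxy)-2-oxo-6-(propan-2-yl)-3-[(triisopropylsilyloxy)methyl]cyclohex-3-en-1-yl (E)-4-(tert-butyldimethylsilyloxy)-2-methylbut-2-enoate
Product: 22 CNP0254776.1, (1R,5S,6S)-3-(hydroxymethyl)-5-(isobutyryloxy)-2-oxo-6-(propan-2-yl)cyclohex-3-en-1-yl (E)-4-hydroxy-2-methylbut-2-enoate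
Conditions: HF·pyridine, pyridine, THF, 0 °C → rt
Reagents that add atoms: none
Why: Buffered HF·pyridine removes both primary silyl ethers (TIPS at C7, TBS on the side chain) under non-basic conditions, so neither ester migrates, is cleaved, or eliminates.

**Compound list**

1 | furan-3-ylmethanol | OCc1ccoc1 | starting material
2 | 3-methylbut-2-enal | CC(C)=CC=O | starting material
3 | 2-lithio-3-(lithiooxymethyl)furan (formed in situ) | [Li]OCc1ccoc1[Li] | intermediate
4 | (±)-1-[3-(hydroxymethyl)furan-2-yl]-3-methylbut-2-en-1-ol | CC(C)=CC(O)c1occc1CO | intermediate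
5 | (±)-3-methyl-1-{3-[(triisopropylsilyloxy)methyl]furan-2-yl}but-2-en-1-ol | CC(C)=CC(O)c1occc1CO[Si](C(C)C)(C(C)C)C(C)C | intermediate
6 | 3-methyl-1-{3-[(triisopropylsilyloxy)methyl]furan-2-yl}but-2-en-1-one | CC(C)=CC(=O)c1occc1CO[Si](C(C)C)(C(C)C)C(C)C | intermediate
7 | (R)-3-methyl-1-{3-[(triisopropylsilyloxy)methyl]furan-2-yl}but-2-en-1-ol | CC(C)=C[C@@H](O)c1occc1CO[Si](C(C)C)(C(C)C)C(C)C | intermediate
8 | (R)-2-[3-methyl-1-(triethylsilyloxy)but-2-en-1-yl]-3-[(triisopropylsilyloxy)methyl]furan | CC(C)=C[C@@H](O[Si](CC)(CC)CC)c1occc1CO[Si](C(C)C)(C(C)C)C(C)C | intermediate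
9 | furan endoperoxide of 8 (2,3,7-trioxabicyclo[2.2.1]hept-5-ene; bridgehead configuration undefined; formed in situ) | CC(C)=C[C@@H](O[Si](CC)(CC)CC)C12OOC(O1)C=C2CO[Si](C(C)C)(C(C)C)C(C)C | intermediate
10 | (2Z,5R)-7-methyl-4-oxo-5-(triethylsilyloxy)-3-[(triisopropylsilyloxy)methyl]octa-2,6-dienal | O=C/C=C(/CO[Si](C(C)C)(C(C)C)C(C)C)C(=O)[C@H](O[Si](CC)(CC)CC)C=C(C)C | intermediate
11 | (4R,5S,6R)-4-hydroxy-5-(prop-1-en-2-yl)-6-(triethylsilyloxy)-2-[(triisopropylsilyloxy)methyl]cyclohex-2-en-1-one | CC[Si](CC)(CC)O[C@H]1C(=O)C(CO[Si](C(C)C)(C(C)C)C(C)C)=C[C@@H](O)[C@@H]1C(C)=C | intermediate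
12 | isobutyric acid | CC(C)C(O)=O | starting material
13 | (1S,5R,6S)-4-oxo-6-(prop-1-en-2-yl)-5-(triethylsilyloxy)-3-[(triisopropylsilyloxy)methyl]cyclohex-2-en-1-yl 2-methylpropanoate | CC[Si](CC)(CC)O[C@H]1C(=O)C(CO[Si](C(C)C)(C(C)C)C(C)C)=C[C@H](OC(=O)C(C)C)[C@@H]1C(C)=C | intermediate
14 | (1S,5R,6S)-4-oxo-6-(propan-2-yl)-5-(triethylsilyloxy)-3-[(triisopropylsilyloxy)methyl]cyclohex-2-en-1-yl 2-methylpropanoate | CC[Si](CC)(CC)O[C@H]1C(=O)C(CO[Si](C(C)C)(C(C)C)C(C)C)=C[C@H](OC(=O)C(C)C)[C@@H]1C(C)C | intermediate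
15 | (1S,5R,6R)-5-hydroxy-4-oxo-6-(propan-2-yl)-3-[(triisopropylsilyloxy)methyl]cyclohex-2-en-1-yl 2-methylpropanoate | O[C@H]1C(=O)C(CO[Si](C(C)C)(C(C)C)C(C)C)=C[C@H](OC(=O)C(C)C)[C@@H]1C(C)C | intermediate
16 | (tert-butyldimethylsilyloxy)acetaldehyde | CC(C)(C)[Si](C)(C)OCC=O | starting material
17 | ethyl 2-(triphenylphosphoranylidene)propanoate | CCOC(=O)C(C)=P(c1ccccc1)(c1ccccc1)c1ccccc1 | starting material
18 | ethyl (E)-4-(tert-butyldimethylsilyloxy)-2-methylbut-2-enoate | C/C(=C\CO[Si](C)(C)C(C)(C)C)C(=O)OCC | intermediate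
19 | (E)-4-(tert-butyldimethylsilyloxy)-2-methylbut-2-enoic acid | C/C(=C\CO[Si](C)(C)C(C)(C)C)C(=O)O | intermediate
20 | mixed anhydride of 19 with 2,4,6-trichlorobenzoic acid (formed in situ) | C/C(=C\CO[Si](C)(C)C(C)(C)C)C(=O)OC(=O)c1c(Cl)cc(Cl)cc1Cl | intermediate
21 | (1R,5S,6S)-5-(isobutyryloxy)-2-oxo-6-(propan-2-yl)-3-[(triisopropylsilyloxy)methyl]cyclohex-3-en-1-yl (E)-4-(tert-butyldimethylsilyloxy)-2-methylbut-2-enoate | C/C(=C\CO[Si](C)(C)C(C)(C)C)C(=O)O[C@H]1C(=O)C(CO[Si](C(C)C)(C(C)C)C(C)C)=C[C@H](OC(=O)C(C)C)[C@@H]1C(C)C | intermediate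
22 | CNP0254776.1, (1R,5S,6S)-3-(hydroxymethyl)-5-(isobutyryloxy)-2-oxo-6-(propan-2-yl)cyclohex-3-en-1-yl (E)-4-hydroxy-2-methylbut-2-enoate | C/C(=C\CO)C(=O)O[C@H]1C(=O)C(CO)=C[C@H](OC(=O)C(C)C)[C@@H]1C(C)C | target

**Step count and risks**

Total step count: 14. Longest linear sequence: 12 steps (steps 1–10, 13 and 14, from furan-3-ylmethanol).

Steps most likely to fail:

1. Step 7 (ene cyclisation). The aluminium-bound keto-enal may isomerise from Z to E, or close through the C3 silyl ether oxygen (pyranone-type closure), before the weakly nucleophilic alkene attacks. The cationic intermediate may also be captured by chloride instead of transferring hydrogen. The fallback gives the ene donor an activating silyl group so that a mild Lewis acid suffices. It sets out from the dilithio species 3 and returns at 11.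
 - 3 is acylated with N-methoxy-N-methylbut-2-ynamide (THF, −78 °C) to give the ynone 1-[3-(hydroxymethyl)furan-2-yl]but-2-yn-1-one F1.
 - TIPSCl/imidazole gives 1-{3-[(triisopropylsilyloxy)methyl]furan-2-yl}but-2-yn-1-one F2.
 - Conjugate addition of (Me3SiCH2)2CuLi (THF, −78 °C) gives 3-methyl-1-{3-[(triisopropylsilyloxy)methyl]furan-2-yl}-4-(trimethylsilyl)but-2-en-1-one F3; either alkene geometry serves.
 - Oxazaborolidine reduction as in step 4 gives (R)-3-methyl-1-{3-[(triisopropylsilyloxy)methyl]furan-2-yl}-4-(trimethylsilyl)but-2-en-1-ol F4.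
 - TESCl/imidazole gives (R)-2-[3-methyl-1-(triethylsilyloxy)-4-(trimethylsilyl)but-2-en-1-yl]-3-[(triisopropylsilyloxy)methyl]furan F5.
 - Photooxygenation and Me2S as in step 6 give (2Z,5R)-7-methyl-4-oxo-5-(triethylsilyloxy)-3-[(triisopropylsilyloxy)methyl]-8-(trimethylsilyl)octa-2,6-dienal F6.
 - BF3·OEt2 (CH2Cl2, −78 °C) closes C4–C5 by intramolecular Hosomi–Sakurai allylation with loss of the silyl group, giving 11 under the same allylic-strain control.

2. Step 4 (oxazaborolidine reduction). Both ketone substituents are planar π-systems, so facial discrimination may be poor or reversed. The fallback sets C3 by the face of an aldehyde instead. It sets out from 3 and returns at 7.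
 - Formylation with DMF gives 3-(hydroxymethyl)furan-2-carbaldehyde F7.
 - TIPSCl/imidazole gives 3-[(triisopropylsilyloxy)methyl]furan-2-carbaldehyde F8.
 - Catalytic asymmetric alkenylzinc addition then gives 7 directly. The reagent is 2-methylprop-1-enyl(ethyl)zinc, from 2-methylprop-1-enyllithium and EtZnCl with LiCl sequestered by N,N,N',N'-tetraethylethylenediamine. The ligand is (+)-MIB [(2R)-3-exo-morpholinoisoborneol], the enantiomer that should direct the alkenyl group to the Re face of the aldehyde (toluene/hexane, 0 °C).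

3. Step 8 (Mitsunobu inversion). Displacement by the weakly acidic isobutyric acid may be slow at the hindered C5. The oxyphosphonium intermediate could then eliminate towards a cyclohexadienone that aromatises, or the acid could be delivered with retention. The fallback separates inversion from acylation. It sets out from 11 and returns at 13.
 - Mitsunobu reaction with the more acidic chloroacetic acid (PPh3, DIAD, toluene) gives the inverted ester (1S,5R,6S)-4-oxo-6-(prop-1-en-2-yl)-5-(triethylsilyloxy)-3-[(triisopropylsilyloxy)methyl]cyclohex-2-en-1-yl chloroacetate F9.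
 - Brief methanolysis (K2CO3 cat., MeOH, 0 °C) gives the 4,5-cis alcohol (4S,5S,6R)-4-hydroxy-5-(prop-1-en-2-yl)-6-(triethylsilyloxy)-2-[(triisopropylsilyloxy)methyl]cyclohex-2-en-1-one F10.
 - Isobutyric anhydride, Et3N and DMAP (CH2Cl2) acylate it with retention to 13.
 - F10 is also what a 4,5-cis-selective ene reaction would deliver, so the same acylation covers that outcome of step 7.

**Further compounds**

F1 | step 7 | 1-[3-(hydroxymethyl)furan-2-yl]but-2-yn-1-one | CC#CC(=O)c1occc1CO
F2 | step 7 | 1-{3-[(triisopropylsilyloxy)methyl]furan-2-yl}but-2-yn-1-one | CC#CC(=O)c1occc1CO[Si](C(C)C)(C(C)C)C(C)C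
F3 | step 7 | 3-methyl-1-{3-[(triisopropylsilyloxy)methyl]furan-2-yl}-4-(trimethylsilyl)but-2-en-1-one | C[Si](C)(C)CC(C)=CC(=O)c1occc1CO[Si](C(C)C)(C(C)C)C(C)C
F4 | step 7 | (R)-3-methyl-1-{3-[(triisopropylsilyloxy)methyl]furan-2-yl}-4-(trimethylsilyl)but-2-en-1-ol | C[Si](C)(C)CC(C)=C[C@@H](O)c1occc1CO[Si](C(C)C)(C(C)C)C(C)C
F5 | step 7 | (R)-2-[3-methyl-1-(triethylsilyloxy)-4-(trimethylsilyl)but-2-en-1-yl]-3-[(triisopropylsilyloxy)methyl]furan | C[Si](C)(C)CC(C)=C[C@@H](O[Si](CC)(CC)CC)c1occc1CO[Si](C(C)C)(C(C)C)C(C)C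
F6 | step 7 | (2Z,5R)-7-methyl-4-oxo-5-(triethylsilyloxy)-3-[(triisopropylsilyloxy)methyl]-8-(trimethylsilyl)octa-2,6-dienal | O=C/C=C(/CO[Si](C(C)C)(C(C)C)C(C)C)C(=O)[C@H](O[Si](CC)(CC)CC)C=C(C)C[Si](C)(C)C
F7 | step 4 | 3-(hydroxymethyl)furan-2-carbaldehyde | O=Cc1occc1CO
F8 | step 4 | 3-[(triisopropylsilyloxy)methyl]furan-2-carbaldehyde | O=Cc1occc1CO[Si](C(C)C)(C(C)C)C(C)C
F9 | step 8 | (1S,5R,6S)-4-oxo-6-(prop-1-en-2-yl)-5-(triethylsilyloxy)-3-[(triisopropylsilyloxy)methyl]cyclohex-2-en-1-yl chloroacetate | CC[Si](CC)(CC)O[C@H]1C(=O)C(CO[Si](C(C)C)(C(C)C)C(C)C)=C[C@H](OC(=O)CCl)[C@@H]1C(C)=C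
F10 | step 8 | (4S,5S,6R)-4-hydroxy-5-(prop-1-en-2-yl)-6-(triethylsilyloxy)-2-[(triisopropylsilyloxy)methyl]cyclohex-2-en-1-one | CC[Si](CC)(CC)O[C@H]1C(=O)C(CO[Si](C(C)C)(C(C)C)C(C)C)=C[C@H](O)[C@@H]1C(C)=C
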